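**Hidden constants.** The constants of this flask were hidden, so I started from what its readings could give. Solid L dissolves as G, gas X dissolves as D, G and D make E, E turns into Z and back, and G with E makes Q.

| setting | Thursday's | Sunday's | flask |
|---|---|---|---|
| L | 0.12 M | 0.12 M | 0.12 M |
| X | 22 mM (held) | 22 mM (held) | 22 mM (held) |
| temperature | 60 °C | 66 °C | 60 °C |
| remark | the very flask that is asked about, followed so far | run made earlier |  |
| time |  |  | 8.0 d |

| run | time / h | E / % |
|---|---|---|
| Thursday's | 8.00 | 16 |
| Thursday's | 20.0 | 32 |
| Thursday's | 40.0 | 28 |
| Thursday's | 60.0 | 20 |
| Thursday's | 96.0 | 26 |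
| Thursday's | 120 | 30 |
| Sunday's | 8.00 | 14 |
| Sunday's | 20.0 | 29 |
| Sunday's | 40.0 | 29 |
| Sunday's | 60.0 | 31 |
| Sunday's | 96.0 | 27 |
| Sunday's | 120 | 30 |

(standard deviation of a reading: 2 percentage points)

- alpha: at 8.0 d take out 90 % of the E then present, then wait 4.0 d
- eta: change nothing and wait 4.0 d more
- gamma: at 8.0 d raise the temperature by 20 K, then wait 4.0 d

- in percentages every species weighs as the L in it: one Q counts as two
- as a solid, counted per litre of solution: L
- at the start none of D is dissolved
- what is taken out of E is counted as made
- the numbers in the tables scatter with a standard deviation of 2 percentage points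
- reactions considered so far: G + E -> Q; G + D -> E; E <-> Z; L <-> G; X <-> D
- at the start none of L is in solution

- E, in percent of the L first charged, at 8.0 d
- which option adds most E ("none" when 2 percentage points or less is all one gets) (alpha / eta / gamma / none)
- E present, with what was taken out counted in, in percent of the L first charged, after alpha
- E present, with what was taken out counted in, in percent of the L first charged, after gamma

**First way.** I replaced Thursday's curve from 40.0 h onward by its mean, 26.0 %, which carries about 1 percentage point of scatter. To check that replacement I dropped the low reading of 20 %, and the mean became 28.0 %, so the choice moves it by 2 points. The asked 8.0 d lies later than the last reading, and I took the mean as E there.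

**Second way.** Sunday's run has the same charge at 66 °C, and a frozen level should repeat in it. Its mean over the same times is 29.2 %, higher than Thursday's by 3.2 points, which is 2.30 times the scatter of that difference. The two ways part, and Sunday's cheats as a value for this flask, since that run was warmer. I kept Thursday's mean and read the gap as a weak temperature signal.

**Split ratio.** A level that moves with temperature looks to me like two tanks joined by a pipe, E and Z. As an assumption I counted the whole rest of the charge as Z and neglected Q. That gives the split ratio r, [Z]/[E] at rest, the equilibrium constant of E and Z, as a reading with the scatter of the means: 2.85 on Thursday and 2.42 on Sunday.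

**My reckoning.** In alpha, taking 90 % of the E out lets the remainder split again by r, so I expected 43.3 % with the removed E counted. For gamma I repeated the Sunday step of r over 20 K, which gave 37.7 %. I chose alpha, knowing that the gamma figure rests on the gap of 3.2 points between two means.

**The forecast.** The forecast gave 28.5 % (26 % to 31 %) for now, 29 % (26.5 % to 36 %) after alpha, 28.5 % (24 % to 32 %) after gamma, and none as best, holding that “removing E, waiting or heating should add almost nothing”. My 26.0 % for now stood lower than its figure, my alpha higher than its figure, and my gamma higher than its figure.

**The result.** The flask gave 24.8 % at 8.0 d, 41.3 % after alpha and 45.1 % after gamma, so gamma was best.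

    G + E → Q (k = 0.760 M⁻¹ h⁻¹, Ea = 59.0 kJ mol⁻¹)
    G + D → E (k = 58.0 M⁻¹ h⁻¹, Ea = 66.0 kJ mol⁻¹)
    E ⇌ Z (K = 2.80, k = 0.130 h⁻¹, Ea = 100 kJ mol⁻¹, ΔH = −46.0 kJ mol⁻¹)
    L ⇌ G, rate k4*(cs4 - [G]) while solid is left; crystals form when [G] > cs4 (solubility = 43.0 mM, k = 0.120 h⁻¹)
    X ⇌ D, rate k5*(csat - [D]) (kL = 0.480 h⁻¹)
    (constants at 60 °C)

In the flask, E and Z relax with a half-life of 3.93 h, both ways together by this step alone, short against 8.0 d. Applied to the flask's 24.8 % of E and 69.5 % of Z, my r returns 41.1 % for alpha. At 85 °C the neighbour flask held 44.1 % of Z against 50.2 % of E, a ratio of 0.878, lower than the 1.44 that the Sunday step of r reaches there.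

All runs stem from a simulated flask for substances that don't exist.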